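**Strategy.** The target is the ester of 15‑O‑acetylisocupressic acid with the tertiary C4 hydroxyl of cryptomeridiol (eudesmane numbering), so the last C–O bond is made by acylation. The eudesmane B ring (C5–C10) is born five‑membered. A Dowd–Beckwith radical ring expansion inserts C6 into a cyclopentanone between the ketone carbon (future C5) and the ester‑bearing carbon (future C7). It exploits the 1,3‑relation of C5 and C7 in ring B and turns the ester carbon into C11. The precursor is a bromomethyl β‑keto ester made from 2‑methylcyclopentanone. C10 is then set by an auxiliary‑controlled Robinson annulation; C7, C5 and C4 follow by substrate control.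

Key step: step 3

Remark on numbering: eudesmane numbering is used for the alcohol half (C4 carries the ester oxygen, C5/C10 are the ring fusion, C7 carries C11 with the free tertiary hydroxyl, ring B = C5–C10), and labdane numbering for the acid half.
Assumption: isocupressic acid (17) is bought as a natural‑product reference substance.

**Step 1**
Reactants: 1 2‑methylcyclopentanone
Product: 2 methyl 3‑methyl‑2‑oxocyclopentane‑1‑carboxylate
Conditions: NaH (2.2 equiv), (MeO)2CO, THF, reflux; then aq HCl
Reagents that add atoms: dimethyl carbonate, COC(=O)OC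
Why: Claisen‑type C‑carbomethoxylation of the ketone enolate, which should end at the unsubstituted α‑carbon because only that β‑keto ester can be drained off as its stabilised enolate.

**Step 2**
Reactants: 2 methyl 3‑methyl‑2‑oxocyclopentane‑1‑carboxylate
Product: 3 methyl 1‑(bromomethyl)‑3‑methyl‑2‑oxocyclopentane‑1‑carboxylate
Conditions: NaH, CH2Br2 (excess), THF–HMPA, 0 °C → reflux
Reagents that add atoms: dibromomethane, BrCBr
Why: SN2 C‑alkylation of the β‑keto ester sodium enolate with dibromomethane builds the quaternary carbon (future C7); both diastereomers serve, since this centre is destroyed in step 3.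

**Step 3**
Reactants: 3 methyl 1‑(bromomethyl)‑3‑methyl‑2‑oxocyclopentane‑1‑carboxylate
Product: 4 methyl 4‑methyl‑3‑oxocyclohexane‑1‑carboxylate
Conditions: Bu3SnH (1.2 equiv, syringe pump), AIBN (cat.), PhH (0.02 M), 80 °C
Reagents that add atoms: none
Why: Dowd–Beckwith ring expansion: Bu3Sn• abstracts bromine, the primary radical adds 3‑exo‑trig to the ketone carbonyl, and the bicyclo[3.1.0] alkoxy radical fragments at the internal C–C bond to the tertiary, ester‑stabilised radical of the six‑membered ring, which takes hydrogen from the stannane. The closest known reaction is the stannane‑mediated one‑carbon expansion of methyl 1‑(bromomethyl)‑2‑oxocyclopentanecarboxylate to methyl 3‑oxocyclohexanecarboxylate. No ring is closed for good: the only closure is the transient 3‑exo‑trig cyclopropane, and its cleavage enlarges the five‑membered ring by the CH2 that becomes C6. The new stereocentre (future C7, α to the ester) arises from uncontrolled hydrogen transfer and need not be controlled, because it is equilibrated in step 5; the methyl‑bearing carbon is epimerisable next to the ketone. The step needs rearrangement to outrun direct reduction of the primary radical, and fragmentation toward the expanded ring; the low stannane concentration and the ester, which makes the ring‑expanded radical the most stable one, should secure both.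

**Step 4**
Reactants: 4 methyl 4‑methyl‑3‑oxocyclohexane‑1‑carboxylate; 5 (R)‑1‑phenylethylamine; 6 ethyl vinyl ketone
Product: 9 methyl (4S)‑4‑methyl‑3‑oxo‑4‑(3‑oxopentyl)cyclohexane‑1‑carboxylate, via imine 7 (not isolated), via alkylated imine 8 (not isolated)
Conditions: 5, TsOH (cat.), PhMe, Dean–Stark; then 6, THF, 40 °C; then 10% aq AcOH, rt
Reagents that add atoms: water, O
Why: d'Angelo asymmetric Michael addition: the more substituted secondary enamine tautomer of chiral imine 7 should add to the enone through a chair‑like aza‑ene transition state anti to the phenyl group, regioselectively at the methyl‑bearing carbon, setting the quaternary centre (future C10) as S with the (R)‑amine, while the ester‑bearing carbon stays a mixture that converges in step 5.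

**Step 5**
Reactants: 9 methyl (4S)‑4‑methyl‑3‑oxo‑4‑(3‑oxopentyl)cyclohexane‑1‑carboxylate
Product: 10 methyl (2R,4aS)‑4a,8‑dimethyl‑7‑oxo‑1,2,3,4,4a,5,6,7‑octahydronaphthalene‑2‑carboxylate
Conditions: NaOMe, MeOH, reflux
Reagents that add atoms: none
Why: The intramolecular aldol condensation that completes the Robinson annulation closes ring A as the conjugated enone, and methoxide should equilibrate the centre α to the ester to the equatorial 7β‑ester, cis to the angular methyl group (thermodynamic control relayed from C10).

**Step 6**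
Reactants: 10 methyl (2R,4aS)‑4a,8‑dimethyl‑7‑oxo‑1,2,3,4,4a,5,6,7‑octahydronaphthalene‑2‑carboxylate
Product: 11 1,3‑dithiolane of 10 at the enone carbonyl (C3)
Conditions: HSCH2CH2SH, BF3·OEt2, AcOH, rt
Reagents that add atoms: ethane‑1,2‑dithiol, SCCS
Why: Lewis‑acid dithioketalisation should take only the ketone, leaving the methyl ester and the tetrasubstituted C4=C5 double bond in place.

**Step 7**
Reactants: 11 1,3‑dithiolane of 10
Product: 12 methyl (2R,4aR)‑4a,8‑dimethyl‑1,2,3,4,4a,5,6,7‑octahydronaphthalene‑2‑carboxylate
Conditions: Raney Ni (W‑2), EtOH, reflux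
Reagents that add atoms: none
Why: Mozingo desulfurisation removes the C3 oxygen function as CH2; the tetrasubstituted alkene should resist hydrogenation and is already the most stable double‑bond isomer.

**Step 8**
Reactants: 12 methyl (2R,4aR)‑4a,8‑dimethyl‑1,2,3,4,4a,5,6,7‑octahydronaphthalene‑2‑carboxylate
Product: 13 (+)‑γ‑eudesmol
Conditions: MeMgBr (3.5 equiv), THF, 0 °C → rt; aq NH4Cl
Reagents that add atoms: methylmagnesium bromide, C[Mg]Br
Why: Double Grignard addition to the ester turns the ester carbon into the C11 dimethylcarbinol without touching C7.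

**Step 9**
Reactants: 13 (+)‑γ‑eudesmol
Product: 14 γ‑eudesmol triethylsilyl ether
Conditions: TESOTf, 2,6‑lutidine, CH2Cl2, −78 → 0 °C
Reagents that add atoms: triethylsilyl trifluoromethanesulfonate, CC[Si](CC)(CC)OS(=O)(=O)C(F)(F)F
Why: Silyl triflate silylation masks the C11 hydroxyl, so that the C4 hydroxyl made next is the only free one at the acylation stage.

**Step 10**
Reactants: 14 γ‑eudesmol triethylsilyl ether
Product: 16 11‑O‑triethylsilylcryptomeridiol, via alkylborane 15 (not isolated)
Conditions: BH3·THF (excess), THF, 0 °C → rt; then NaOH, H2O2, 0 °C → rt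
Reagents that add atoms: hydrogen peroxide, OO
Why: Hydroboration–oxidation: borane should add syn from the α‑face, opposite the axial angular methyl group, with boron at the less hindered C4 and hydrogen at C5, and oxidation with retention then gives the 4α‑ol with 5α‑H (trans‑decalin).

**Step 11**
Reactants: 17 isocupressic acid
Product: 18 15‑O‑acetylisocupressic acid
Conditions: Ac2O, pyridine, DMAP (cat.), CH2Cl2, rt; aqueous work‑up
Reagents that add atoms: acetic anhydride, CC(=O)OC(C)=O
Why: DMAP‑catalysed O‑acetylation of the primary allylic alcohol; any mixed anhydride at the hindered C19 acid is hydrolysed on work‑up.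

**Step 12**
Reactants: 18 15‑O‑acetylisocupressic acid; 16 11‑O‑triethylsilylcryptomeridiol
Product: 21 11‑O‑triethylsilyl ether of the target ester, via acid chloride 19 (not isolated), via potassium alkoxide 20 (not isolated)
Conditions: 18, Me2C=C(Cl)NMe2 (Ghosez), CH2Cl2, 0 °C → rt, concentrate; 16, KHMDS, THF, −78 → 0 °C; combine, 0 → 50 °C
Reagents that add atoms: none
Why: Acylation of a tertiary potassium alkoxide by an acid chloride that is made under neutral conditions and has no α‑hydrogen (no ketene, no epimerisation); the configuration at C4 is retained because its C–O bond is not touched, and esters from any minor enantiomer of 16 are diastereomers that can be removed here.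

**Step 13**
Reactants: 21 11‑O‑triethylsilyl ether of the target ester
Product: 22 CNP0141048.1 (cryptomeridiol 4‑O‑[15‑acetoxylabda‑8(17),13E‑dien‑19‑oate])
Conditions: HF·pyridine, pyridine/THF, 0 °C → rt
Reagents that add atoms: none
Why: Buffered fluoride cleavage of the tertiary silyl ether should leave the allylic acetate, the hindered tertiary ester and both alkenes untouched.

**Compound list**

1 | 2‑methylcyclopentanone (racemic) | CC1CCCC1=O | starting material
2 | methyl 3‑methyl‑2‑oxocyclopentane‑1‑carboxylate (racemic, both diastereomers) | COC(=O)C1CCC(C)C1=O | intermediate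
3 | methyl 1‑(bromomethyl)‑3‑methyl‑2‑oxocyclopentane‑1‑carboxylate (racemic, both diastereomers) | COC(=O)C1(CBr)CCC(C)C1=O | intermediate
4 | methyl 4‑methyl‑3‑oxocyclohexane‑1‑carboxylate (racemic, cis/trans) | COC(=O)C1CCC(C)C(=O)C1 | intermediate
5 | (R)‑1‑phenylethylamine (chiral auxiliary) | C[C@@H](N)c1ccccc1 | starting material
6 | ethyl vinyl ketone (pent‑1‑en‑3‑one) | C=CC(=O)CC | starting material
7 | imine of 4 with 5 (ring centres unassigned) | COC(=O)C1CCC(C)C(=N[C@H](C)c2ccccc2)C1 | intermediate
8 | alkylated imine: (R)‑1‑phenylethyl imine of 9 (quaternary carbon S, ester carbon both epimers) | CCC(=O)CC[C@]1(C)CCC(C(=O)OC)CC1=N[C@H](C)c1ccccc1 | intermediate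
9 | methyl (4S)‑4‑methyl‑3‑oxo‑4‑(3‑oxopentyl)cyclohexane‑1‑carboxylate (both epimers at C1) | CCC(=O)CC[C@]1(C)CCC(C(=O)OC)CC1=O | intermediate
10 | methyl (2R,4aS)‑4a,8‑dimethyl‑7‑oxo‑1,2,3,4,4a,5,6,7‑octahydronaphthalene‑2‑carboxylate (3‑oxo‑Δ4, 7β‑ester, 10β‑methyl in eudesmane terms) | CC1=C2C[C@H](C(=O)OC)CC[C@@]2(C)CCC1=O | intermediate
11 | 1,3‑dithiolane of 10 at the enone carbonyl | CC1=C2C[C@H](C(=O)OC)CC[C@@]2(C)CCC13SCCS3 | intermediate
12 | methyl (2R,4aR)‑4a,8‑dimethyl‑1,2,3,4,4a,5,6,7‑octahydronaphthalene‑2‑carboxylate | CC1=C2C[C@H](C(=O)OC)CC[C@@]2(C)CCC1 | intermediate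
13 | (+)‑γ‑eudesmol, 2‑[(2R,4aR)‑4a,8‑dimethyl‑1,2,3,4,4a,5,6,7‑octahydronaphthalen‑2‑yl]propan‑2‑ol | CC1=C2C[C@H](C(C)(C)O)CC[C@@]2(C)CCC1 | intermediate
14 | γ‑eudesmol triethylsilyl ether | CC1=C2C[C@H](C(C)(C)O[Si](CC)(CC)CC)CC[C@@]2(C)CCC1 | intermediate
15 | alkylborane: 4α‑boryl adduct of 14 (5α‑H) | B[C@]1(C)CCC[C@]2(C)CC[C@@H](C(C)(C)O[Si](CC)(CC)CC)C[C@H]21 | intermediate
16 | 11‑O‑triethylsilylcryptomeridiol, (1R,4aR,7R,8aR)‑1,4a‑dimethyl‑7‑{2‑[(triethylsilyl)oxy]propan‑2‑yl}decahydronaphthalen‑1‑ol | O[C@]1(C)CCC[C@]2(C)CC[C@@H](C(C)(C)O[Si](CC)(CC)CC)C[C@H]21 | intermediate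
17 | isocupressic acid, 15‑hydroxylabda‑8(17),13E‑dien‑19‑oic acid | C=C1CC[C@@H]2[C@](C)(CCC[C@]2(C)C(=O)O)[C@H]1CC/C(C)=C/CO | starting material
18 | 15‑O‑acetylisocupressic acid | C=C1CC[C@@H]2[C@](C)(CCC[C@]2(C)C(=O)O)[C@H]1CC/C(C)=C/COC(C)=O | intermediate
19 | acid chloride of 18 | C=C1CC[C@@H]2[C@](C)(CCC[C@]2(C)C(=O)Cl)[C@H]1CC/C(C)=C/COC(C)=O | intermediate
20 | potassium alkoxide of 16 | [K+].[O-][C@]1(C)CCC[C@]2(C)CC[C@@H](C(C)(C)O[Si](CC)(CC)CC)C[C@H]21 | intermediate
21 | 11‑O‑triethylsilyl ether of the target ester | C=C1CC[C@@H]2[C@](C)(CCC[C@]2(C)C(=O)O[C@]2(C)CCC[C@]3(C)CC[C@@H](C(C)(C)O[Si](CC)(CC)CC)C[C@H]32)[C@H]1CC/C(C)=C/COC(C)=O | intermediate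
22 | CNP0141048.1, cryptomeridiol 4‑O‑[15‑acetoxylabda‑8(17),13E‑dien‑19‑oate] | C=C1CC[C@@H]2[C@](C)(CCC[C@]2(C)C(=O)O[C@]2(C)CCC[C@]3(C)CC[C@@H](C(C)(C)O)C[C@H]32)[C@H]1CC/C(C)=C/COC(C)=O | target

**Totals.** Total step count: 13. Longest linear sequence: 12 steps (steps 1–10, 12, 13).

**Steps most likely to fail**

Step 12 (esterification). Both partners are neopentyl‑type, so the alkoxide may fail to reach the acyl carbon or may instead take the acetyl group from the allylic acetate. The fallback makes the C4–O bond by O‑alkylation instead of O‑acylation. It sets out from 16: trichloroacetonitrile with catalytic DBU should give the tertiary trichloroacetimidate F1. Heating F1 with the free acid 18 in toluene, without added acid, should protonate the imidate and generate a C4 cation–carboxylate ion pair. Collapse on the less hindered equatorial α‑face would give 21, where the fallback rejoins the route; elimination to olefin is the expected loss.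

Step 10 (hydroboration). Boron may add at C5 instead of C4, facial control may be poor, or the tertiary borane may migrate. The fallback sets out from 14: a Schenck ene reaction with singlet oxygen (O2, tetraphenylporphyrin, hν, CH2Cl2) should place oxygen at C4 on the α‑face and abstract hydrogen from C6, geminal to the bulky C10, giving the 4α‑hydroperoxy‑Δ5 compound F2. Triphenylphosphine reduces it to the 4α‑hydroxy‑Δ5 compound F3. Hydroxyl‑directed hydrogenation with Crabtree's catalyst should then deliver hydrogen to C5 on the α‑face and return to the route at 16.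

Step 3 (radical ring expansion). The primary radical may be reduced before it closes onto the carbonyl, or tin residues may complicate isolation. The fallback sets out from 2 and also bypasses step 2: zinc‑carbenoid homologation of the β‑keto ester (Et2Zn, CH2I2, CH2Cl2, 0 °C → rt; aq NH4Cl) proceeds through a zinc cyclopropanolate that fragments to the ring‑expanded γ‑keto ester. It comes back to the route at 4; no new compound is made (F0).

**Further compounds**

F1 | step 12 | C4 trichloroacetimidate of 16 | N=C(O[C@]1(C)CCC[C@]2(C)CC[C@@H](C(C)(C)O[Si](CC)(CC)CC)C[C@H]21)C(Cl)(Cl)Cl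
F2 | step 10 | 4α‑hydroperoxy‑Δ5 compound (11‑O‑TES) | OO[C@]1(C)CCC[C@]2(C)CC[C@@H](C(C)(C)O[Si](CC)(CC)CC)C=C21
F3 | step 10 | 4α‑hydroxy‑Δ5 compound (11‑O‑TES) | O[C@]1(C)CCC[C@]2(C)CC[C@@H](C(C)(C)O[Si](CC)(CC)CC)C=C21
F0 | step 3 | none | none
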